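**Pl**an

- Core atoms carry isochromene numbers and lactone atoms carry primes. In the carbocycle C4a–C5–C6–C7–C8–C8a, the methylated, oxygenated C7 lies para to C4a, C6 is a ketone and C8a bears C1. This is the imprint of a 7-oxanorbornadiene whose oxygen bridge joined C7 and C4a, made from a 2,5-disubstituted 3-silyloxyfuran and an ynal.
- The retrosynthesis cuts O2–C3 (alkyne cycloisomerisation), then C8–C3' together with the C4a–O bridge bond (Michael addition/E1cB), then C7–C8 and C4a–C8a (Diels–Alder), and last the C4a–C4 bond of the furan (acetylide addition to a chlorotetronate).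
- Forward, the side-chain enyne is made first, then the furan; the Diels–Alder reaction closes the carbocycle, the lactone opens the bridge, and the pyran ring closes last. Chlorine and the C3–C4 alkyne are built into the furan so that no halogenating or acylating agent ever meets the β-keto lactone.
- Stereochemistry: side-chain C5 comes from (S)-2-methylbutan-1-ol and C6' from ethyl (S)-3-hydroxybutanoate. C7 is set by the catalyst-controlled cycloaddition and C8 by exo attack on the bicycle. C3' is under thermodynamic control.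

Key step: step 10

Assumption: C3' lies between two carbonyl groups and epimerises through its enol, so the (3'R) keto form of the target is taken as the epimer reached at equilibrium; intermediates are drawn as diketones without a descriptor at that carbon.

**Route**

Step 1
Reactants: 1 (S)-2-methylbutan-1-ol
Product: 2 (S)-2-methylbutanal
Conditions: TEMPO [(2,2,6,6-tetramethylpiperidin-1-yl)oxyl] (5 mol %), PhI(OAc)2, CH2Cl2, 0 °C to rt; dried solution used directly
Reagents that add atoms: none
Why: Oxoammonium (TEMPO) oxidation of a primary alcohol stops at the aldehyde under neutral, non-enolising conditions, so the α-stereocentre should survive.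

Step 2
Reactants: 2 (S)-2-methylbutanal; 3 2-(triphenyl-λ5-phosphanylidene)propanal
Product: 4 (2E,4S)-2,4-dimethylhex-2-enal
Conditions: PhMe, 80 °C, sealed vessel
Reagents that add atoms: none
Why: The Wittig reaction with this α-methyl, formyl-stabilised ylide should give the trisubstituted (E)-enal without any base that could epimerise C4.

Step 3
Reactants: 4 (2E,4S)-2,4-dimethylhex-2-enal; 5 diethyl [3-(trimethylsilyl)prop-2-yn-1-yl]phosphonate
Product: 6 trimethyl[(3E,5E,7S)-5,7-dimethylnona-3,5-dien-1-yn-1-yl]silane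
Conditions: 5, LiN(SiMe3)2, THF, −78 °C; then 4, −78 °C to 0 °C
Reagents that add atoms: none
Why: The Horner–Wadsworth–Emmons olefination of an enal with the lithiated propargylic phosphonate should form the new disubstituted alkene with high E selectivity and keep the silyl-capped alkyne in place.

Step 4
Reactants: 6 trimethyl[(3E,5E,7S)-5,7-dimethylnona-3,5-dien-1-yn-1-yl]silane
Product: 7 (3E,5E,7S)-5,7-dimethylnona-3,5-dien-1-yne
Conditions: K2CO3 (20 mol %), MeOH, rt
Reagents that add atoms: none
Why: Carbonate-catalysed methanolysis of the alkynyl C–Si bond (protodesilylation) is general for trimethylsilylalkynes and does not affect the diene or the stereocentre.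

Step 5
Reactants: 8 4-methoxyfuran-2(5H)-one
Product: 9 4-methoxy-5-methylfuran-2(5H)-one
Conditions: LiN(iPr)2, THF, −78 °C; MeI, −78 °C to −20 °C
Reagents that add atoms: iodomethane, CI
Why: Deprotonation at C5 gives the 2-oxidofuran dienolate of the vinylogous carbonate, which is methylated at C5 (γ-alkylation of a tetronate); the new centre is racemic and is erased when the ring becomes a furan.

Step 6
Reactants: 9 4-methoxy-5-methylfuran-2(5H)-one
Product: 10 3-chloro-4-methoxy-5-methylfuran-2(5H)-one
Conditions: NCS, DMF, rt to 50 °C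
Reagents that add atoms: N-chlorosuccinimide, O=C1CCC(=O)N1Cl
Why: Electrophilic chlorination of the β-alkoxy enoate can only occur at C3, its enol-ether β-carbon, which places chlorine on the future C5 before any halogen-sensitive group is present.

Step 7
Reactants: 7 (3E,5E,7S)-5,7-dimethylnona-3,5-dien-1-yne; 10 3-chloro-4-methoxy-5-methylfuran-2(5H)-one
Product: 12 4-chloro-5-[(3E,5E,7S)-5,7-dimethylnona-3,5-dien-1-yn-1-yl]-2-methylfuran-3(2H)-one, via hemiketal adduct 11 (not isolated)
Conditions: 7, n-BuLi, THF, −78 °C; anhydrous CeCl3, −78 °C; 10, −78 °C; then 1 M aq. HCl, THF, rt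
Reagents that add atoms: water, O
Why: 1,2-Addition of the weakly basic cerium acetylide to the lactone carbonyl, followed by acid-promoted loss of water and hydrolysis of the methyl enol ether, is a Stork–Danheiser-type carbonyl transposition that converts the tetronate into the 5-alkynylfuran-3(2H)-one; both C2 epimers are carried on because that centre becomes sp2 in step 8.

Step 8
Reactants: 12 4-chloro-5-[(3E,5E,7S)-5,7-dimethylnona-3,5-dien-1-yn-1-yl]-2-methylfuran-3(2H)-one
Product: 13 {[4-chloro-5-[(3E,5E,7S)-5,7-dimethylnona-3,5-dien-1-yn-1-yl]-2-methylfuran-3-yl]oxy}tri(propan-2-yl)silane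
Conditions: TIPSOTf, Et3N, CH2Cl2, 0 °C
Reagents that add atoms: triisopropylsilyl trifluoromethanesulfonate, CC(C)[Si](C(C)C)(C(C)C)OS(=O)(=O)C(F)(F)F
Why: Soft enolisation and O-silylation of the furan-3(2H)-one with a silyl triflate and a tertiary amine aromatises the ring to the 3-silyloxyfuran, the bulky triisopropylsilyl group being chosen for resistance to the acidic catalyst of step 10.

Step 9
Reactants: 14 3,3-diethoxyprop-1-yne
Product: 15 prop-2-ynal
Conditions: 2 M aq. H2SO4, 0 °C to rt; extraction into CH2Cl2, dried (MgSO4), used at once as a titrated solution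
Reagents that add atoms: water, O
Why: Acid-catalysed acetal hydrolysis liberates the ynal, which is handled only in cold solution because it is volatile and prone to polymerise.

Step 10
Reactants: 13 {[4-chloro-5-[(3E,5E,7S)-5,7-dimethylnona-3,5-dien-1-yn-1-yl]-2-methylfuran-3-yl]oxy}tri(propan-2-yl)silane; 15 prop-2-ynal
Product: 16 (1R,4S)-6-chloro-1-[(3E,5E,7S)-5,7-dimethylnona-3,5-dien-1-yn-1-yl]-4-methyl-5-{[tri(propan-2-yl)silyl]oxy}-7-oxabicyclo[2.2.1]hepta-2,5-diene-2-carbaldehyde
Conditions: 1-(2-methylphenyl)-3,3-diphenyltetrahydro-1H,3H-pyrrolo[1,2-c][1,3,2]oxazaborole (20 mol %, the enantiomer that gives the 1R,4S adduct), HNTf2 (18 mol %), CH2Cl2, −78 °C; Et3N quench; product used without delay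
Reagents that add atoms: none
Why: Proposed new method: coordination of the formyl oxygen of 15 to the chiral oxazaborolidinium ion lowers the LUMO of the ynal, and the furan adds in a concerted but asynchronous [4+2] cycloaddition in which furan C2 (the enol-ether β-carbon, future C7) bonds first to the ynal β-carbon (future C8) and furan C5 (future C4a) bonds to the formyl-bearing carbon (future C8a). The closest known reactions are oxazaborolidinium-catalysed enantioselective Diels–Alder reactions of furans and of acetylenic carbonyl dienophiles, and the uncatalysed cycloadditions of 3-silyloxyfurans with acetylenic dienophiles; pairing a 3-silyloxyfuran with an ynal under such a catalyst is the untested element. The six-membered carbocycle is closed by suprafacial [4+2] cycloaddition across the furan 2,5-positions, which at the same time turns the furan into the two 2,5-dihydrofuran rings of the 7-oxanorbornadiene. Both bridgehead stereocentres form in this one suprafacial event, so their relative configuration is fixed by geometry and their absolute configuration by the catalyst, which shields one face of the coordinated ynal. The step needs para regiochemistry (secured by the 3-silyloxy group, which makes C2 the most nucleophilic terminus), reaction at the furan and not at the side-chain diene (the furan is far more electron-rich), and cycloaddition across C≡C in preference to aldol addition at C=O (favoured by low temperature and the fully substituted C2 terminus); the bulky silyl group and a slight excess of oxazaborolidine over HNTf2 guard against protodesilylation and opening of the adduct.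

Step 11
Reactants: 17 ethyl (S)-3-hydroxybutanoate; 18 tert-butyl acetate
Product: 19 tert-butyl (5S)-5-hydroxy-3-oxohexanoate
Conditions: LiN(iPr)2 (3.5 equiv), 18 (3.5 equiv), THF, −78 °C; then 17, −78 °C to −30 °C; AcOH quench
Reagents that add atoms: none
Why: A crossed Claisen condensation with excess lithium enolate of 18 (which also deprotonates the hydroxyl group and the product) gives the δ-hydroxy-β-keto ester with the carbinol centre untouched.

Step 12
Reactants: 19 tert-butyl (5S)-5-hydroxy-3-oxohexanoate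
Product: 20 (6S)-6-methyloxane-2,4-dione
Conditions: CF3CO2H, CH2Cl2, 0 °C to rt
Reagents that add atoms: none
Why: Acidolysis of the tert-butyl ester with concurrent lactonisation by the δ-hydroxyl group closes the six-membered β-keto lactone faster than the β-keto acid can decarboxylate, and the stereocentre is a spectator.

Step 13
Reactants: 16 (1R,4S)-6-chloro-1-[(3E,5E,7S)-5,7-dimethylnona-3,5-dien-1-yn-1-yl]-4-methyl-5-{[tri(propan-2-yl)silyl]oxy}-7-oxabicyclo[2.2.1]hepta-2,5-diene-2-carbaldehyde; 20 (6S)-6-methyloxane-2,4-dione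
Product: 22 (5S,6S)-3-chloro-2-[(3E,5E,7S)-5,7-dimethylnona-3,5-dien-1-yn-1-yl]-5-hydroxy-5-methyl-6-[(6S)-6-methyl-2,4-dioxooxan-3-yl]-4-{[tri(propan-2-yl)silyl]oxy}cyclohexa-1,3-diene-1-carbaldehyde, via exo Michael adduct 21 (not isolated)
Conditions: DBU [1,8-diazabicyclo[5.4.0]undec-7-ene] (20 mol %), THF, −20 °C to rt
Reagents that add atoms: none
Why: Michael addition of the soft enolate of 20 to the strained enal should occur on the exo face, syn to the oxygen bridge, which sets C8; the aldehyde enolate so formed then expels the bridging alkoxide from C4a (E1cB opening of the oxanorbornene), freeing the C7 hydroxyl cis to the lactone and passing the proton on from the next molecule of 20.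

Step 14
Reactants: 22 (5S,6S)-3-chloro-2-[(3E,5E,7S)-5,7-dimethylnona-3,5-dien-1-yn-1-yl]-5-hydroxy-5-methyl-6-[(6S)-6-methyl-2,4-dioxooxan-3-yl]-4-{[tri(propan-2-yl)silyl]oxy}cyclohexa-1,3-diene-1-carbaldehyde
Product: 23 (5S,6S)-3-chloro-2-[(3E,5E,7S)-5,7-dimethylnona-3,5-dien-1-yn-1-yl]-4,5-dihydroxy-5-methyl-6-[(6S)-6-methyl-2,4-dioxooxan-3-yl]cyclohexa-1,3-diene-1-carbaldehyde
Conditions: HF·pyridine, pyridine, THF, 0 °C
Reagents that add atoms: none
Why: The silyl enol ether is a vinylogous silyl ester of the aldehyde and should be cleaved rapidly by buffered fluoride (desilylation), giving the vinylogous acid without disturbing C7, C8 or the alkyne.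

Step 15
Reactants: 23 (5S,6S)-3-chloro-2-[(3E,5E,7S)-5,7-dimethylnona-3,5-dien-1-yn-1-yl]-4,5-dihydroxy-5-methyl-6-[(6S)-6-methyl-2,4-dioxooxan-3-yl]cyclohexa-1,3-diene-1-carbaldehyde
Product: 24 (7S,8S)-5-chloro-3-[(1E,3E,5S)-3,5-dimethylhepta-1,3-dien-1-yl]-7-hydroxy-7-methyl-8-[(3R,6S)-6-methyl-2,4-dioxooxan-3-yl]-7,8-dihydro-6H-isochromen-6-one
Conditions: Au(OAc)3 (5 mol %), CF3CO2H (2 equiv), ClCH2CH2Cl, rt
Reagents that add atoms: none
Why: Gold-catalysed 6-endo-dig cycloisomerisation of the o-alkynyl aldehyde, the established closure of 6H-isochromen-6-one cores, gives a pyrylium-type vinylgold species that loses the enol proton to form the C4a=C5–C6=O chromophore and is protodeaurated; no stereocentre is formed or touched, and C3' settles by enolisation.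

**Compound list**

1 | (S)-2-methylbutan-1-ol | CC[C@H](C)CO | starting material
2 | (S)-2-methylbutanal | CC[C@H](C)C=O | intermediate
3 | 2-(triphenyl-λ5-phosphanylidene)propanal | CC(C=O)=P(c1ccccc1)(c1ccccc1)c1ccccc1 | starting material
4 | (2E,4S)-2,4-dimethylhex-2-enal | CC[C@H](C)/C=C(C)/C=O | intermediate
5 | diethyl [3-(trimethylsilyl)prop-2-yn-1-yl]phosphonate | CCOP(=O)(CC#C[Si](C)(C)C)OCC | starting material
6 | trimethyl[(3E,5E,7S)-5,7-dimethylnona-3,5-dien-1-yn-1-yl]silane | CC[C@H](C)/C=C(C)/C=C/C#C[Si](C)(C)C | intermediate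
7 | (3E,5E,7S)-5,7-dimethylnona-3,5-dien-1-yne | CC[C@H](C)/C=C(C)/C=C/C#C | intermediate
8 | 4-methoxyfuran-2(5H)-one (methyl tetronate) | COC1=CC(=O)OC1 | starting material
9 | 4-methoxy-5-methylfuran-2(5H)-one (racemic) | COC1=CC(=O)OC1C | intermediate
10 | 3-chloro-4-methoxy-5-methylfuran-2(5H)-one (racemic) | COC1=C(Cl)C(=O)OC1C | intermediate
11 | 3-chloro-2-[(3E,5E,7S)-5,7-dimethylnona-3,5-dien-1-yn-1-yl]-4-methoxy-5-methyl-2,5-dihydrofuran-2-ol (hemiketal adduct, diastereomer mixture, formed in the flask) | CC[C@H](C)/C=C(C)/C=C/C#CC1(O)OC(C)C(OC)=C1Cl | intermediate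
12 | 4-chloro-5-[(3E,5E,7S)-5,7-dimethylnona-3,5-dien-1-yn-1-yl]-2-methylfuran-3(2H)-one (both C2 epimers) | CC[C@H](C)/C=C(C)/C=C/C#CC1=C(Cl)C(=O)C(C)O1 | intermediate
13 | {[4-chloro-5-[(3E,5E,7S)-5,7-dimethylnona-3,5-dien-1-yn-1-yl]-2-methylfuran-3-yl]oxy}tri(propan-2-yl)silane | CC[C@H](C)/C=C(C)/C=C/C#Cc1oc(C)c(O[Si](C(C)C)(C(C)C)C(C)C)c1Cl | intermediate
14 | 3,3-diethoxyprop-1-yne | CCOC(OCC)C#C | starting material
15 | prop-2-ynal | C#CC=O | intermediate
16 | (1R,4S)-6-chloro-1-[(3E,5E,7S)-5,7-dimethylnona-3,5-dien-1-yn-1-yl]-4-methyl-5-{[tri(propan-2-yl)silyl]oxy}-7-oxabicyclo[2.2.1]hepta-2,5-diene-2-carbaldehyde | C[C@@]12O[C@@](C#C/C=C/C(C)=C/[C@@H](C)CC)(C(Cl)=C1O[Si](C(C)C)(C(C)C)C(C)C)C(C=O)=C2 | intermediate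
17 | ethyl (S)-3-hydroxybutanoate | CCOC(=O)C[C@H](C)O | starting material
18 | tert-butyl acetate | CC(=O)OC(C)(C)C | starting material
19 | tert-butyl (5S)-5-hydroxy-3-oxohexanoate | C[C@H](O)CC(=O)CC(=O)OC(C)(C)C | intermediate
20 | (6S)-6-methyloxane-2,4-dione | C[C@H]1CC(=O)CC(=O)O1 | intermediate
21 | 3-chloro-4-[(3E,5E,7S)-5,7-dimethylnona-3,5-dien-1-yn-1-yl]-1-methyl-6-exo-[(6S)-6-methyl-2,4-dioxooxan-3-yl]-2-{[tri(propan-2-yl)silyl]oxy}-7-oxabicyclo[2.2.1]hept-2-ene-5-carbaldehyde (exo Michael adduct, formed in the flask; C5 and lactone C3 not fixed) | C[C@@]12O[C@@](C#C/C=C/C(C)=C/[C@@H](C)CC)(C(Cl)=C1O[Si](C(C)C)(C(C)C)C(C)C)C(C=O)[C@@H]2C3C(=O)C[C@H](C)OC3=O | intermediate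
22 | (5S,6S)-3-chloro-2-[(3E,5E,7S)-5,7-dimethylnona-3,5-dien-1-yn-1-yl]-5-hydroxy-5-methyl-6-[(6S)-6-methyl-2,4-dioxooxan-3-yl]-4-{[tri(propan-2-yl)silyl]oxy}cyclohexa-1,3-diene-1-carbaldehyde | C[C@]1(O)[C@@H](C2C(=O)C[C@H](C)OC2=O)C(C=O)=C(C#C/C=C/C(C)=C/[C@@H](C)CC)C(Cl)=C1O[Si](C(C)C)(C(C)C)C(C)C | intermediate
23 | (5S,6S)-3-chloro-2-[(3E,5E,7S)-5,7-dimethylnona-3,5-dien-1-yn-1-yl]-4,5-dihydroxy-5-methyl-6-[(6S)-6-methyl-2,4-dioxooxan-3-yl]cyclohexa-1,3-diene-1-carbaldehyde (vinylogous acid) | C[C@]1(O)[C@@H](C2C(=O)C[C@H](C)OC2=O)C(C=O)=C(C#C/C=C/C(C)=C/[C@@H](C)CC)C(Cl)=C1O | intermediate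
24 | (7S,8S)-5-chloro-3-[(1E,3E,5S)-3,5-dimethylhepta-1,3-dien-1-yl]-7-hydroxy-7-methyl-8-[(3R,6S)-6-methyl-2,4-dioxooxan-3-yl]-7,8-dihydro-6H-isochromen-6-one (CNP0584120.1) | CC[C@H](C)/C=C(C)/C=C/C1=CC2=C(Cl)C(=O)[C@@](C)(O)[C@@H]([C@@H]3C(=O)C[C@H](C)OC3=O)C2=CO1 | target

**Count**

Total steps: 15. Longest linear sequence: 10 steps (1, 2, 3, 4, 7, 8, 10, 13, 14, 15).

**Steps most likely to fail**

1. Step 10. The silyloxyfuran may attack the activated formyl carbon in an aldol sense instead of the alkyne. The acidic catalyst may also desilylate the furan or open the oxygen bridge of the adduct, or facial discrimination may be poor. Whichever enantiomer of the catalyst gives 16 is used (the two are equally available).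

   Fallback with known chemistry: 13 and 15 are combined without catalyst in toluene at 0 °C to rt, the thermal cycloaddition of a 3-silyloxyfuran with an acetylenic dienophile. This should give 16 together with its bridgehead diastereomer, the (1S,4R) adduct F1. The mixture is taken through the conditions of step 13 with enantiopure 20. The adduct F1 then passes through its own exo Michael adduct F2 to the (5R,6R) ring-opened diastereomer F3. F3 differs from 22 in the configuration of the core relative to two fixed stereocentres and is removed by chromatography. The route is rejoined at 22.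

2. Step 13. The conjugate adduct may fragment by retro-Diels–Alder reaction before the bridge opens. The weakly nucleophilic lactone enolate may add sluggishly or through oxygen, or exo selectivity may be incomplete.

   Fallback: 16 is treated with the more nucleophilic open-chain β-keto ester 19 and catalytic DBU in THF. The reaction should pass through the exo Michael adduct F4 to the ring-opened keto ester, tert-butyl (5S)-2-[(1S,6S)-4-chloro-3-[(3E,5E,7S)-5,7-dimethylnona-3,5-dien-1-yn-1-yl]-2-formyl-6-hydroxy-6-methyl-5-{[tri(propan-2-yl)silyl]oxy}cyclohexa-2,4-dien-1-yl]-5-hydroxy-3-oxohexanoate F5. Treatment with CF3CO2H in CH2Cl2 then cleaves the tert-butyl ester, closes the lactone and hydrolyses the silyl enol ether in one operation. The route is rejoined at 23.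

3. Step 7. The acetylide may deprotonate the tetronate at C5 instead of adding. It may also displace methoxide by addition–elimination at C4, or the transposition may stall at the hemiketal.

   Fallback: 10 is reduced with iBu2AlH (CH2Cl2, −78 °C) to the lactol 3-chloro-4-methoxy-5-methyl-2,5-dihydrofuran-2-ol F6. Dilute acid transposes it to 4-chloro-2-methylfuran-3(2H)-one F7, the hydride version of the same transposition. Silylation with TIPSOTf/Et3N gives [(4-chloro-2-methylfuran-3-yl)oxy]tri(propan-2-yl)silane F8. Lithiation at C5 with n-BuLi (THF, −78 °C) and quenching with I2 gives [(4-chloro-5-iodo-2-methylfuran-3-yl)oxy]tri(propan-2-yl)silane F9. Sonogashira coupling of F9 with 7 (PdCl2(PPh3)2, CuI, Et3N, THF, rt) forms the C4a–C4 bond. The route is rejoined at 13.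

**Further compounds**

F1 | step 10 | (1S,4R)-6-chloro-1-[(3E,5E,7S)-5,7-dimethylnona-3,5-dien-1-yn-1-yl]-4-methyl-5-{[tri(propan-2-yl)silyl]oxy}-7-oxabicyclo[2.2.1]hepta-2,5-diene-2-carbaldehyde | C[C@]12O[C@](C#C/C=C/C(C)=C/[C@@H](C)CC)(C(Cl)=C1O[Si](C(C)C)(C(C)C)C(C)C)C(C=O)=C2
F2 | step 10 | exo Michael adduct of F1 and 20 (bridgehead-epimeric series of 21) | C[C@]12O[C@](C#C/C=C/C(C)=C/[C@@H](C)CC)(C(Cl)=C1O[Si](C(C)C)(C(C)C)C(C)C)C(C=O)[C@H]2C3C(=O)C[C@H](C)OC3=O
F3 | step 10 | (5R,6R)-3-chloro-2-[(3E,5E,7S)-5,7-dimethylnona-3,5-dien-1-yn-1-yl]-5-hydroxy-5-methyl-6-[(6S)-6-methyl-2,4-dioxooxan-3-yl]-4-{[tri(propan-2-yl)silyl]oxy}cyclohexa-1,3-diene-1-carbaldehyde | C[C@@]1(O)[C@H](C2C(=O)C[C@H](C)OC2=O)C(C=O)=C(C#C/C=C/C(C)=C/[C@@H](C)CC)C(Cl)=C1O[Si](C(C)C)(C(C)C)C(C)C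
F4 | step 13 | exo Michael adduct of 16 and 19 (formed in the flask) | C[C@@]12O[C@@](C#C/C=C/C(C)=C/[C@@H](C)CC)(C(Cl)=C1O[Si](C(C)C)(C(C)C)C(C)C)C(C=O)[C@@H]2C(C(=O)OC(C)(C)C)C(=O)C[C@H](C)O
F5 | step 13 | tert-butyl (5S)-2-[(1S,6S)-4-chloro-3-[(3E,5E,7S)-5,7-dimethylnona-3,5-dien-1-yn-1-yl]-2-formyl-6-hydroxy-6-methyl-5-{[tri(propan-2-yl)silyl]oxy}cyclohexa-2,4-dien-1-yl]-5-hydroxy-3-oxohexanoate | C[C@]1(O)[C@@H](C(C(=O)OC(C)(C)C)C(=O)C[C@H](C)O)C(C=O)=C(C#C/C=C/C(C)=C/[C@@H](C)CC)C(Cl)=C1O[Si](C(C)C)(C(C)C)C(C)C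
F6 | step 7 | 3-chloro-4-methoxy-5-methyl-2,5-dihydrofuran-2-ol | COC1=C(Cl)C(O)OC1C
F7 | step 7 | 4-chloro-2-methylfuran-3(2H)-one | CC1OC=C(Cl)C1=O
F8 | step 7 | [(4-chloro-2-methylfuran-3-yl)oxy]tri(propan-2-yl)silane | Cc1occ(Cl)c1O[Si](C(C)C)(C(C)C)C(C)C
F9 | step 7 | [(4-chloro-5-iodo-2-methylfuran-3-yl)oxy]tri(propan-2-yl)silane | Cc1oc(I)c(Cl)c1O[Si](C(C)C)(C(C)C)C(C)C
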